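Prinsepiol is C2-symmetric: ring 1 (C7–O–C9′–C8′–C8) and ring 2 (C7′–O–C9–C8–C8′) share the cis-diol bond C8–C8′. Cutting only the C7–aryl and C7′–aryl bonds leaves a twice hydroxymethylated L-tartrate whose carboxyl carbons are C7 and C7′. The precursor is therefore propellane bis-lactone 8, with rings 1 and 2 already closed as γ-lactones and an acetonide tying the C8/C8′ oxygens. The key step exploits the two equivalent, non-enolisable lactone carbonyls C7 and C7′, each flanked by a quaternary carbinol carbon: two aryllithiums 11 add once each and stop at bis-hemiketal 13, forming both aryl–carbon bonds in one operation. Silane reduction anti to the acetonide then sets C7 and C7′.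

Key step: step 5

Remarks on the chemistry:
- Labels: C7/C7′ are the benzylic carbons, C8/C8′ the carbinol bridgeheads, C9/C9′ the OCH2 carbons.
- Configuration: the target is (7R,7′R,8S,8′S), with each aryl group cis to the bridgehead hydroxyls. The bridgeheads are (R,R) in 1–13 and (S,S) in 14–16 with unchanged geometry, because C7/C7′ drop in CIP rank once the hemiketal is reduced.
- Assumption: 12 and 13 form as mixtures of anomers at C7 and C7′; one anomer is drawn and both converge in step 6.
- Compound 1 is a catalogue compound, the acetonide of dimethyl L-tartrate.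

Step 1
Reactants: 1 dimethyl (4R,5R)-2,2-dimethyl-1,3-dioxolane-4,5-dicarboxylate; 2 benzyl chloromethyl ether
Product: 4 dimethyl (4R,5R)-4-[(benzyloxy)methyl]-2,2-dimethyl-1,3-dioxolane-4,5-dicarboxylate, via lithium enolate 3 (not isolated)
Conditions: LiN(iPr)2 (1.1 equiv), THF/DMPU, −78 °C; 2, −78 → −40 °C
Reagents that add atoms: benzyl chloromethyl ether (compound 2), ClCOCc1ccccc1
Why: Alkylation of a lithium ester enolate: the dioxolane enolate survives at −78 °C because its β C–O bond lies near the enolate plane, and this enolate is known to take alkyl halides on the face cis to the ester on the neighbouring carbon, so the two esters stay trans and C4 keeps its geometry (net retention, 4R).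

Step 2
Reactants: 4 dimethyl (4R,5R)-4-[(benzyloxy)methyl]-2,2-dimethyl-1,3-dioxolane-4,5-dicarboxylate; 2 benzyl chloromethyl ether
Product: 6 dimethyl (4R,5R)-4,5-bis[(benzyloxy)methyl]-2,2-dimethyl-1,3-dioxolane-4,5-dicarboxylate, via lithium enolate 5 (not isolated)
Conditions: LiN(iPr)2 (1.2 equiv), THF/DMPU, −78 °C; 2, −78 → −30 °C
Reagents that add atoms: benzyl chloromethyl ether (compound 2), ClCOCc1ccccc1
Why: Second ester enolate alkylation of the same type: entry cis to the neighbouring ester is now also entry anti to the bulkier benzyloxymethyl group on the adjacent quaternary carbon, so both effects should favour the C2-symmetric (4R,5R) diester with retention at C5.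

Step 3
Reactants: 6 dimethyl (4R,5R)-4,5-bis[(benzyloxy)methyl]-2,2-dimethyl-1,3-dioxolane-4,5-dicarboxylate
Product: 8 (1R,5R)-1,5-(isopropylidenedioxy)-3,7-dioxabicyclo[3.3.0]octane-2,6-dione, via diol diester 7 (not isolated)
Conditions: H2 (1 atm), Pd(OH)2/C, EtOAc, rt; filter; PPTS (cat.), PhMe, 60 °C
Reagents that add atoms: none
Why: Hydrogenolysis of benzyl ethers followed by acid-catalysed double γ-lactonisation: each hydroxymethyl group lies cis to the ester on the neighbouring carbon, so both cis-fused lactones close by acyl substitution without touching a stereocentre, and the electron-poor ketal tolerates the catalytic acid.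

Step 4
Reactants: 9 4-bromo-2-methoxyphenol
Product: 10 (4-bromo-2-methoxyphenoxy)(tert-butyl)dimethylsilane
Conditions: TBSCl, imidazole, DMF, rt
Reagents that add atoms: tert-butyldimethylsilyl chloride, CC(C)(C)[Si](C)(C)Cl
Why: Silylation of a phenol with a silyl chloride and imidazole; the aryl silyl ether withstands bromine–lithium exchange at −78 °C and is removed by fluoride at the end.

Step 5
Reactants: 8 (1R,5R)-1,5-(isopropylidenedioxy)-3,7-dioxabicyclo[3.3.0]octane-2,6-dione; 10 (4-bromo-2-methoxyphenoxy)(tert-butyl)dimethylsilane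
Product: 13 (1R,5R)-2,6-bis[4-(tert-butyldimethylsilyloxy)-3-methoxyphenyl]-1,5-(isopropylidenedioxy)-3,7-dioxabicyclo[3.3.0]octane-2,6-diol (bis-hemiketal; anomers), via aryllithium 11 (not isolated), via dilithium bis-hemiketalate 12 (not isolated)
Conditions: 10 (2.5 equiv), n-BuLi (2.4 equiv), THF, −78 °C; add 8 in THF, −78 °C; AcOH, −78 °C → rt
Reagents that add atoms: none
Why: Each aryllithium 11 adds to a γ-lactone carbonyl (C7, then C7′) to give a five-membered lithium hemiketalate that does not collapse to the ketone at −78 °C, so each carbonyl takes exactly one aryl group and dilithium salt 12 is protonated cold to 13. The closest known reaction type is the addition of aryllithiums to aldonolactones in C-aryl glycoside synthesis, here run twice on one C2-symmetric substrate. No ring is closed or opened: rings 1 and 2 and the acetonide ring pass through unchanged, and the only new bonds are C7–aryl and C7′–aryl. No lasting stereocentre is set; the hemiketal carbons form as anomers and are erased in step 6, while C8 and C8′ are quaternary and cannot epimerise. The selectivity needed is mono-addition at each carbonyl without enolisation or ring cleavage, and the substrate secures it through the absence of α-hydrogen atoms at C8/C8′, the gem-disubstitution that holds each hemiketalate ring shut, and the rigid propellane, which keeps the C7 alkoxide too far from C7′ to bridge. A slight deficit of n-BuLi relative to 10 leaves no butyllithium to compete.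

Step 6
Reactants: 13 (1R,5R)-2,6-bis[4-(tert-butyldimethylsilyloxy)-3-methoxyphenyl]-1,5-(isopropylidenedioxy)-3,7-dioxabicyclo[3.3.0]octane-2,6-diol
Product: 14 (1S,2R,5S,6R)-2,6-bis[4-(tert-butyldimethylsilyloxy)-3-methoxyphenyl]-1,5-(isopropylidenedioxy)-3,7-dioxabicyclo[3.3.0]octane
Conditions: Et3SiH (6 equiv), BF3·OEt2 (3 equiv), CH2Cl2, −78 → −40 °C; Et3N, then aq. NaHCO3, cold
Reagents that add atoms: none
Why: Ionic hydrogenation of hemiketals (silane with a Lewis acid, as for lactone-derived C-aryl glycosides): each hemiketal ionises to an aryl-conjugated cyclic oxocarbenium ion whose face toward the acetonide lies under the endo methyl group, so hydride should arrive from the open face in the cleft between rings 1 and 2 and leave H trans and the aryl group cis to the bridgehead oxygen, i.e. (7R,7′R), while the low temperature keeps the ketal and the new benzylic ethers from ionising.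

Step 7
Reactants: 14 (1S,2R,5S,6R)-2,6-bis[4-(tert-butyldimethylsilyloxy)-3-methoxyphenyl]-1,5-(isopropylidenedioxy)-3,7-dioxabicyclo[3.3.0]octane
Product: 15 (1S,2R,5S,6R)-2,6-bis[4-(tert-butyldimethylsilyloxy)-3-methoxyphenyl]-3,7-dioxabicyclo[3.3.0]octane-1,5-diol
Conditions: AcOH/THF/H2O (3:1:1), 45 °C
Reagents that add atoms: none
Why: Acid-catalysed ketal hydrolysis: weak aqueous acid should release acetone, helped by relief of the aryl/methyl compression in 14, whereas the benzylic C7–O bonds, deactivated by the oxygenated C8 next to them and by the silylated phenols, should not ionise, so no stereocentre is touched.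

Step 8
Reactants: 15 (1S,2R,5S,6R)-2,6-bis[4-(tert-butyldimethylsilyloxy)-3-methoxyphenyl]-3,7-dioxabicyclo[3.3.0]octane-1,5-diol
Product: 16 prinsepiol, (1S,2R,5S,6R)-2,6-bis(4-hydroxy-3-methoxyphenyl)-3,7-dioxabicyclo[3.3.0]octane-1,5-diol
Conditions: Bu4NF, AcOH (1:1), THF, 0 °C
Reagents that add atoms: none
Why: Fluoride cleavage of aryl silyl ethers, driven by Si–F bond formation and buffered with acetic acid so that the phenoxides are protonated at once and the benzylic ethers never see free base.

Compound list
1 | dimethyl (4R,5R)-2,2-dimethyl-1,3-dioxolane-4,5-dicarboxylate (acetonide of dimethyl L-tartrate) | COC(=O)[C@@H]1OC(C)(C)O[C@H]1C(=O)OC | starting material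
2 | benzyl chloromethyl ether | ClCOCc1ccccc1 | starting material
3 | lithium enolate of 1 | [Li]OC(OC)=C1OC(C)(C)O[C@H]1C(=O)OC | intermediate (not isolated)
4 | dimethyl (4R,5R)-4-[(benzyloxy)methyl]-2,2-dimethyl-1,3-dioxolane-4,5-dicarboxylate | COC(=O)[C@]1(COCc2ccccc2)OC(C)(C)O[C@H]1C(=O)OC | intermediate
5 | lithium enolate of 4 (at C5) | COC(=O)[C@]1(COCc2ccccc2)OC(C)(C)OC1=C(OC)O[Li] | intermediate (not isolated)
6 | dimethyl (4R,5R)-4,5-bis[(benzyloxy)methyl]-2,2-dimethyl-1,3-dioxolane-4,5-dicarboxylate | COC(=O)[C@]1(COCc2ccccc2)OC(C)(C)O[C@@]1(COCc2ccccc2)C(=O)OC | intermediate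
7 | dimethyl (4R,5R)-4,5-bis(hydroxymethyl)-2,2-dimethyl-1,3-dioxolane-4,5-dicarboxylate | COC(=O)[C@]1(CO)OC(C)(C)O[C@@]1(CO)C(=O)OC | intermediate (not isolated)
8 | (1R,5R)-1,5-(isopropylidenedioxy)-3,7-dioxabicyclo[3.3.0]octane-2,6-dione ([3.3.3]propellane bis-lactone) | O=C1OC[C@]2(OC(C)(C)O3)C(=O)OC[C@]123 | intermediate
9 | 4-bromo-2-methoxyphenol | COc1cc(Br)ccc1O | starting material
10 | (4-bromo-2-methoxyphenoxy)(tert-butyl)dimethylsilane | COc1cc(Br)ccc1O[Si](C)(C)C(C)(C)C | intermediate
11 | 4-(tert-butyldimethylsilyloxy)-3-methoxyphenyllithium | [Li]c1ccc(O[Si](C)(C)C(C)(C)C)c(OC)c1 | intermediate (not isolated)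
12 | dilithium salt of bis-hemiketal 13 (one anomer drawn) | COc1cc([C@@]2(O[Li])OC[C@]3(OC(C)(C)O5)[C@@](O[Li])(c4ccc(O[Si](C)(C)C(C)(C)C)c(OC)c4)OC[C@]235)ccc1O[Si](C)(C)C(C)(C)C | intermediate (not isolated)
13 | (1R,5R)-2,6-bis[4-(tert-butyldimethylsilyloxy)-3-methoxyphenyl]-1,5-(isopropylidenedioxy)-3,7-dioxabicyclo[3.3.0]octane-2,6-diol (bis-hemiketal, one anomer drawn) | COc1cc([C@@]2(O)OC[C@]3(OC(C)(C)O5)[C@@](O)(c4ccc(O[Si](C)(C)C(C)(C)C)c(OC)c4)OC[C@]235)ccc1O[Si](C)(C)C(C)(C)C | intermediate
14 | (1S,2R,5S,6R)-2,6-bis[4-(tert-butyldimethylsilyloxy)-3-methoxyphenyl]-1,5-(isopropylidenedioxy)-3,7-dioxabicyclo[3.3.0]octane | COc1cc([C@H]2OC[C@]3(OC(C)(C)O5)[C@@H](c4ccc(O[Si](C)(C)C(C)(C)C)c(OC)c4)OC[C@]235)ccc1O[Si](C)(C)C(C)(C)C | intermediate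
15 | (1S,2R,5S,6R)-2,6-bis[4-(tert-butyldimethylsilyloxy)-3-methoxyphenyl]-3,7-dioxabicyclo[3.3.0]octane-1,5-diol | COc1cc([C@H]2OC[C@]3(O)[C@@H](c4ccc(O[Si](C)(C)C(C)(C)C)c(OC)c4)OC[C@]23O)ccc1O[Si](C)(C)C(C)(C)C | intermediate
16 | prinsepiol, (1S,2R,5S,6R)-2,6-bis(4-hydroxy-3-methoxyphenyl)-3,7-dioxabicyclo[3.3.0]octane-1,5-diol | COc1cc([C@H]2OC[C@]3(O)[C@@H](c4ccc(O)c(OC)c4)OC[C@]23O)ccc1O | target

Total step count: 8. Longest linear sequence: 7 steps (steps 1, 2, 3, 5, 6, 7, 8, from compound 1); the arene branch adds step 4.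

Steps most likely to fail

1. Step 6. What may go wrong: hydride delivery with poor or reversed facial selectivity, since the cleft between rings 1 and 2 is not fully open either. Lewis-acid ionisation of the new benzylic C–O bonds, with epimerisation or reductive ring opening, and reductive cleavage of the ketal are further risks. Fallback, setting out from 13 and coming back at 14, with no Lewis acid and with stereocontrol moved to an open-chain ketone: LiBH(s-Bu)3 in THF (−78 → 0 °C) should reduce the ring-opened keto tautomers of 13 under Felkin–Anh control, with the C8–O bond anti to the incoming hydride, which passes the hydroxymethyl arm and not the quaternary C8′. This should give the (7R,7′R)-tetraol F1. Selective sulfonylation of the two primary hydroxyls (TsCl, pyridine, 0 °C) should give the bis-tosylate F2. NaH in THF then closes rings 1 and 2 by double intramolecular Williamson etherification (5-exo-tet at C9′ and C9), which leaves C7 and C7′ untouched and gives 14.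

2. Step 5. What may go wrong: stalling after one addition for steric reasons, or opening of a lithium hemiketalate to the aryl ketone followed by addition of a further aryl group. Fallback, setting out from 8 and coming back at 13: aminolysis of both lactones with MeNH(OMe)·HCl/AlMe3 (CH2Cl2, 0 °C → rt) should give the ring-opened bis(N-methoxy-N-methylamide) diol F3. Silylation (Et3SiCl, imidazole, DMF) gives the bis(triethylsilyl) ether F4. Aryllithium 11 (THF, −78 °C) then adds in a Weinreb ketone synthesis, in which the chelated adduct cannot take a second aryl group, to give the bis(aryl ketone) F5. PPTS in MeOH at 0 °C removes the two primary triethylsilyl groups, and each freed hydroxymethyl arm closes onto the ketone across the C8–C8′ bond, returning 13.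

3. Step 2. What may go wrong: sluggish alkylation next to a quaternary centre, β-elimination of the crowded enolate, or entry of the electrophile on the wrong face, which gives a diester that cannot lactonise twice. Fallback, setting out from 4 and coming back at 8: hydrogenolysis of 4 (H2, Pd(OH)2/C, EtOAc; then PPTS, PhMe), with lactonisation of the freed hydroxymethyl group onto the C5 ester, should give the cis-fused mono-lactone F6. This also confirms the sense of step 1, since only the 4R isomer can close this ring. Deprotonation at the ring-fusion CH with LiN(iPr)2 (THF, −78 °C) and alkylation with 2 can only take place on the exo face, syn to the angular ester, because the bicycle must stay cis-fused. This gives the benzyloxymethyl lactone F7 with the required configuration by geometric necessity. A second hydrogenolysis with lactonisation under the same conditions closes the second lactone and gives 8.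

Further compounds
F1 | step 6 | (7R,7′R)-tetraol: acetonide of the ring-opened 7,7′,9,9′-tetrahydroxy form, bis-TBS ether | COc1cc([C@@H](O)[C@]2(CO)OC(C)(C)O[C@@]2(CO)[C@H](O)c3ccc(O[Si](C)(C)C(C)(C)C)c(OC)c3)ccc1O[Si](C)(C)C(C)(C)C
F2 | step 6 | 9,9′-bis-tosylate of F1 | COc1cc([C@@H](O)[C@]2(COS(=O)(=O)c3ccc(C)cc3)OC(C)(C)O[C@@]2(COS(=O)(=O)c3ccc(C)cc3)[C@H](O)c3ccc(O[Si](C)(C)C(C)(C)C)c(OC)c3)ccc1O[Si](C)(C)C(C)(C)C
F3 | step 5 | (4R,5R)-4,5-bis(hydroxymethyl)-N4,N5-dimethoxy-N4,N5,2,2-tetramethyl-1,3-dioxolane-4,5-dicarboxamide | CON(C)C(=O)[C@]1(CO)OC(C)(C)O[C@@]1(CO)C(=O)N(C)OC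
F4 | step 5 | bis(triethylsilyl) ether of F3 | CON(C)C(=O)[C@]1(CO[Si](CC)(CC)CC)OC(C)(C)O[C@@]1(CO[Si](CC)(CC)CC)C(=O)N(C)OC
F5 | step 5 | bis(aryl ketone): (4R,5R)-4,5-bis[4-(tert-butyldimethylsilyloxy)-3-methoxybenzoyl]-2,2-dimethyl-4,5-bis[(triethylsilyloxy)methyl]-1,3-dioxolane | COc1cc(C(=O)[C@]2(CO[Si](CC)(CC)CC)OC(C)(C)O[C@@]2(CO[Si](CC)(CC)CC)C(=O)c3ccc(O[Si](C)(C)C(C)(C)C)c(OC)c3)ccc1O[Si](C)(C)C(C)(C)C
F6 | step 2 | methyl (1R,5R)-7,7-dimethyl-4-oxo-3,6,8-trioxabicyclo[3.3.0]octane-1-carboxylate | COC(=O)[C@@]12COC(=O)[C@@H]1OC(C)(C)O2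
F7 | step 2 | methyl (1R,5R)-5-[(benzyloxy)methyl]-7,7-dimethyl-4-oxo-3,6,8-trioxabicyclo[3.3.0]octane-1-carboxylate | COC(=O)[C@@]12COC(=O)[C@]1(COCc3ccccc3)OC(C)(C)O2
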